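**Strategy**

The target is disconnected at C3–C3a and C3'–C3a', the bonds joining each pyrrole ring to its benzo ring. The plan rests on one feature: C3 and C3', the two pyrrole carbons linked by the biaryl bond, are neighbours and can both be carried as the carbonyl carbons of a 1,2-diketone, while each C3a is the benzo-ring carbon ortho to N1 and para to the bromine on C6. A single acid-mediated double cyclodehydration should therefore close both pyrrole rings and deliver the complete 6,6'-dibromo-3,3'-biindole core. Its precursor is butane-2,3-dione bearing an N-(3-bromophenyl)trifluoroacetamido group on C1 and on C4; N-deacylation and bromination at C2 and C2' complete the route.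

Key step: step 3

Remark: the target has no stereocentre; minor 4-bromo regioisomers from step 3 are assumed to be removable by crystallisation or chromatography.

**Route**

Step 1
Reactants: 1 3-bromoaniline; 2 trifluoroacetic anhydride
Product: 3 N-(3-bromophenyl)-2,2,2-trifluoroacetamide
Conditions: TFAA (1.1 equiv), CH2Cl2, 0 °C to rt
Reagents that add atoms: trifluoroacetic anhydride (compound 2), O=C(OC(=O)C(F)(F)F)C(F)(F)F
Why: N-Acylation of the weakly basic aniline by the highly electrophilic anhydride should be fast and clean, and the trifluoroacetyl group makes the N–H acidic enough for carbonate-mediated alkylation in step 2.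

Step 2
Reactants: 3 N-(3-bromophenyl)-2,2,2-trifluoroacetamide (2.1 equiv); 4 1,4-dibromobutane-2,3-dione
Product: 5 N,N'-(2,3-dioxobutane-1,4-diyl)bis[N-(3-bromophenyl)-2,2,2-trifluoroacetamide]
Conditions: K2CO3 (2.2 equiv), MeCN, 0 °C to rt (4 added last)
Reagents that add atoms: none
Why: Twofold SN2 N-alkylation of the potassium anilide by the primary α-bromo ketone carbons, the same reaction type as imide-anion alkylation with α-halo ketones, should proceed at low temperature because the carbonyl-activated C–Br bonds are very reactive and the stabilised amide anion is too weak a base to enolise the diketone extensively.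

Step 3
Reactants: 5 N,N'-(2,3-dioxobutane-1,4-diyl)bis[N-(3-bromophenyl)-2,2,2-trifluoroacetamide]
Product: 7 6,6'-dibromo-1,1'-bis(trifluoroacetyl)-1H,1'H-3,3'-biindole, via monoindolyl ketone 6 (not isolated)
Conditions: TFAA, TFA, reflux (sealed tube, 100 °C, if 6 persists)
Reagents that add atoms: none
Why: Each ketone carbon, activated by protonation in the strong acid, is attacked by the anilide carbon ortho to nitrogen in an intramolecular Friedel–Crafts hydroxyalkylation, and the adduct loses water (taken up by the anhydride) to give the aromatic pyrrole ring, first as 3-acylindole 6 and then as 7. The closest known reaction type is the Bischler-type (Nordlander) cyclodehydration of N-trifluoroacetyl α-anilino acetals and ketones to 1-(trifluoroacetyl)indoles in this same medium. Both rings close in the 5-exo-trig mode, the arene carbon adding to the carbonyl carbon that becomes C3 (or C3') of a ring made of N1, C2, C3, C3a and C7a, with the C=O bond outside the ring. No stereocentre is created, so no stereocontrol is needed. Regioselectivity between the two carbons ortho to nitrogen is required and should favour the one para to bromine (giving the 6-bromo pattern), because the bromine lone pairs direct para and the other carbon is wedged between nitrogen and bromine; attack on the nearer carbonyl is also required and is favoured because only that five-membered adduct can aromatise by dehydration, the six-membered adduct at the far carbonyl having a fully substituted carbinol carbon. The N-trifluoroacetyl groups prevent imine formation and aniline exchange, and the electrophilic vicinal diketone offsets the deactivated ring, although the second ketone, by then a 3-acylindole carbonyl, may need prolonged heating.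

Step 4
Reactants: 7 6,6'-dibromo-1,1'-bis(trifluoroacetyl)-1H,1'H-3,3'-biindole
Product: 8 6,6'-dibromo-1H,1'H-3,3'-biindole
Conditions: K2CO3 (cat.), MeOH/THF, rt
Reagents that add atoms: none
Why: Methanolysis of an N-acylindole should be rapid under mild carbonate catalysis because the trifluoroacetyl carbonyl is strongly electrophilic and the indole nitrogen is a good leaving group, while the aryl bromides are inert.

Step 5
Reactants: 8 6,6'-dibromo-1H,1'H-3,3'-biindole
Product: 9 2,2',6,6'-tetrabromo-1H,1'H-3,3'-biindole (target)
Conditions: NBS (2.05 equiv), THF, −78 °C to 0 °C, dark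
Reagents that add atoms: N-bromosuccinimide, O=C1CCC(=O)N1Br
Why: Electrophilic bromination of a 3-substituted indole should place bromine at C2 and C2' (directly or through a 3-bromoindolenine that shifts bromine to C2 and rearomatises), since C3 is blocked and the C6 bromines temper the benzo rings against further substitution.

**Compound list**

1 | 3-bromoaniline | Nc1cccc(Br)c1 | starting material
2 | trifluoroacetic anhydride | O=C(OC(=O)C(F)(F)F)C(F)(F)F | starting material
3 | N-(3-bromophenyl)-2,2,2-trifluoroacetamide | O=C(Nc1cccc(Br)c1)C(F)(F)F | intermediate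
4 | 1,4-dibromobutane-2,3-dione | O=C(CBr)C(=O)CBr | starting material
5 | N,N'-(2,3-dioxobutane-1,4-diyl)bis[N-(3-bromophenyl)-2,2,2-trifluoroacetamide] | O=C(CN(C(=O)C(F)(F)F)c1cccc(Br)c1)C(=O)CN(C(=O)C(F)(F)F)c1cccc(Br)c1 | intermediate
6 | N-(3-bromophenyl)-N-{2-[6-bromo-1-(trifluoroacetyl)-1H-indol-3-yl]-2-oxoethyl}-2,2,2-trifluoroacetamide (monoindolyl ketone) | O=C(CN(C(=O)C(F)(F)F)c1cccc(Br)c1)c1cn(C(=O)C(F)(F)F)c2cc(Br)ccc12 | intermediate (not isolated)
7 | 6,6'-dibromo-1,1'-bis(trifluoroacetyl)-1H,1'H-3,3'-biindole | O=C(n1cc(-c2cn(C(=O)C(F)(F)F)c3cc(Br)ccc23)c2ccc(Br)cc21)C(F)(F)F | intermediate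
8 | 6,6'-dibromo-1H,1'H-3,3'-biindole | Brc1ccc2c(-c3c[nH]c4cc(Br)ccc34)c[nH]c2c1 | intermediate
9 | 2,2',6,6'-tetrabromo-1H,1'H-3,3'-biindole | Brc1ccc2c(-c3c(Br)[nH]c4cc(Br)ccc34)c(Br)[nH]c2c1 | target

**Step count**

Total steps: 5. Longest linear sequence: 5 steps (1 → 3 → 5 → 7 → 8 → 9).

**Steps most likely to fail**

Step 3 (highest risk). The second ring closure may stall at the 3-acylindole stage. Closure may also occur at the carbon between nitrogen and bromine, or onto the far carbonyl in a six-membered mode, and the forcing acid may degrade the diketone. The fallback forms the two indole rings separately and makes the C3–C3' bond afterwards. It sets out from 1 and returns at 8.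
- Compound 1 is N-alkylated with bromoacetaldehyde diethyl acetal (NaHCO3, EtOH, reflux) to give N-(2,2-diethoxyethyl)-3-bromoaniline F1.
- Acylation with TFAA and Et3N in CH2Cl2 gives N-(3-bromophenyl)-N-(2,2-diethoxyethyl)-2,2,2-trifluoroacetamide F2.
- A single Nordlander cyclisation in TFAA/TFA at reflux gives 6-bromo-1-(trifluoroacetyl)-1H-indole F3.
- Methanolysis with K2CO3 in MeOH gives 6-bromo-1H-indole F4. This compound is also an article of commerce, which would shorten the detour.
- Oxidative C3–C3' homocoupling of F4 with catalytic Pd(OCOCF3)2 (divalent palladium) and Cu(OAc)2 in DMSO at rt should give 8. These are conditions under which the aryl bromides should not undergo oxidative addition.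

Step 2 (second). The bromo diketone may self-condense under base, the anilide may add to a carbonyl, or alkylation may occur on oxygen instead of nitrogen. The fallback introduces the diketone in masked form as an alkyne. It sets out from 3 and returns at 5.
- Compound 3 is alkylated twice with 1,4-dibromobut-2-yne (K2CO3, DMF, rt) to give N,N'-(but-2-yne-1,4-diyl)bis[N-(3-bromophenyl)-2,2,2-trifluoroacetamide] F5.
- The alkyne of F5 is oxidised to the 1,2-diketone with catalytic RuCl3 and NaIO4 (CCl4/MeCN/H2O, 0 °C, short contact time) to give 5.

Step 5 (third). The electron-rich biindole may be over-brominated on the benzo rings or oxidised to oxindole-type products. The fallback replaces electrophilic bromination by directed C2 metalation. It sets out from 8 and returns at 9.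
- Compound 8 is protected with Boc2O and catalytic DMAP in MeCN to give di-tert-butyl 6,6'-dibromo-1H,1'H-3,3'-biindole-1,1'-dicarboxylate F6.
- Deprotonation at C2 and C2' with LiN(iPr)2 in THF at −78 °C, which should not exchange the aryl bromides, and quenching with 1,2-dibromo-1,1,2,2-tetrachloroethane gives di-tert-butyl 2,2',6,6'-tetrabromo-1H,1'H-3,3'-biindole-1,1'-dicarboxylate F7.
- Removal of the carbamates with K2CO3 in warm MeOH gives 9.

**Further compounds**

F1 | step 3 | N-(2,2-diethoxyethyl)-3-bromoaniline | CCOC(CNc1cccc(Br)c1)OCC
F2 | step 3 | N-(3-bromophenyl)-N-(2,2-diethoxyethyl)-2,2,2-trifluoroacetamide | CCOC(CN(C(=O)C(F)(F)F)c1cccc(Br)c1)OCC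
F3 | step 3 | 6-bromo-1-(trifluoroacetyl)-1H-indole | O=C(n1ccc2ccc(Br)cc21)C(F)(F)F
F4 | step 3 | 6-bromo-1H-indole | Brc1ccc2cc[nH]c2c1
F5 | step 2 | N,N'-(but-2-yne-1,4-diyl)bis[N-(3-bromophenyl)-2,2,2-trifluoroacetamide] | O=C(N(CC#CCN(C(=O)C(F)(F)F)c1cccc(Br)c1)c1cccc(Br)c1)C(F)(F)F
F6 | step 5 | di-tert-butyl 6,6'-dibromo-1H,1'H-3,3'-biindole-1,1'-dicarboxylate | CC(C)(C)OC(=O)n1cc(-c2cn(C(=O)OC(C)(C)C)c3cc(Br)ccc23)c2ccc(Br)cc21
F7 | step 5 | di-tert-butyl 2,2',6,6'-tetrabromo-1H,1'H-3,3'-biindole-1,1'-dicarboxylate | CC(C)(C)OC(=O)n1c(Br)c(-c2c(Br)n(C(=O)OC(C)(C)C)c3cc(Br)ccc23)c2ccc(Br)cc21
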